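## Retrosynthetic overview

1. Target ⇒ open-chain epoxy aldehyde/allylic chloride that already carries the 8-senecioate and the free 9-OH. C6–C7 (the bond nature makes from farnesyl C1 to C10) and O6–C12 are formed together, last, by a chromium-mediated macrocyclising allylation–lactonisation.
2. That seco compound ⇒ cross-metathesis (C7=C11) of a vinyl diol monoester with methyl 2-(chloromethyl)acrylate, then oxidation of the primary epoxy alcohol.
3. Vinyl diol monoester ⇒ catalytic enantioselective syn-γ-acyloxyallylation (C8–C9) of a (Z)-2-methyl enal with 3-chloropropenyl senecioate (from acrolein and senecioyl chloride).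
4. (Z)-Enal ⇒ Still–Gennari olefination (C1=C10, Z) of the ozonolysis aldehyde of silylated (2R,3R)-2,3-epoxygeraniol (Sharpless epoxidation of geraniol).
5. Ring order: oxirane first (step 1); ten-membered carbocycle and γ-lactone in one operation at the end (step 10).

Assumption: the SMILES is taken as drawn (1(10)-Z olefin; 4R,5R,6S,7R,8R,9R, i.e. 4α,5β-epoxide, H-6β, H-7α, 8α-ester, 9β-OH; germacrane numbering throughout), and the (S,S)-ligand of step 7 is taken to direct addition to the Si face of the aldehyde (otherwise its enantiomer is used).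

## Route

Step 1
Reactants: 1 geraniol
Product: 3 triethyl{[(2R,3R)-3-methyl-3-(4-methylpent-3-en-1-yl)oxiran-2-yl]methoxy}silane, via (2R,3R)-2,3-epoxygeraniol 2 (not isolated)
Conditions: tBuOOH (1.5 equiv), Ti(OiPr)4 (5 mol%), D-(−)-diethyl tartrate (7 mol%), 4 Å MS, CH2Cl2, −20 °C; then P(OMe)3 (destroys excess peroxide); then Et3SiCl, Et3N, DMAP (cat.), −20 → 0 °C
Reagents that add atoms: tert-butyl hydroperoxide CC(C)(C)OO; chlorotriethylsilane CC[Si](Cl)(CC)CC
Why: Catalytic Sharpless asymmetric epoxidation, in which the D-(−)-tartrate–titanium catalyst delivers oxygen to the allylic alcohol face that gives the (2R,3R)-oxirane (the 4R,5R epoxide of the target, typically about 95% ee) while the remote trisubstituted olefin is left alone, followed by in-situ silylation so that the epoxy alcohol need not be isolated.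

Step 2
Reactants: 3 triethyl{[(2R,3R)-3-methyl-3-(4-methylpent-3-en-1-yl)oxiran-2-yl]methoxy}silane
Product: 5 3-[(2R,3R)-2-methyl-3-{[(triethylsilyl)oxy]methyl}oxiran-2-yl]propanal, via secondary ozonide 4 (not isolated)
Conditions: O3, CH2Cl2, −78 °C; then PPh3, −78 °C → rt
Reagents that add atoms: ozone [O-][O+]=O
Why: Ozonolysis with reductive work-up cleaves the only remaining C=C bond to the aldehyde and acetone, the oxirane and the silyl ether being inert to ozone and to PPh3 at low temperature.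

Step 3
Reactants: 5 3-[(2R,3R)-2-methyl-3-{[(triethylsilyl)oxy]methyl}oxiran-2-yl]propanal; 6 ethyl 2-[bis(2,2,2-trifluoroethoxy)phosphoryl]propanoate
Product: 8 ethyl (2Z)-2-methyl-5-[(2R,3R)-2-methyl-3-{[(triethylsilyl)oxy]methyl}oxiran-2-yl]pent-2-enoate, via potassium phosphonate carbanion 7 (not isolated)
Conditions: 6, KN(SiMe3)2 (1.05 equiv), 18-crown-6 (3 equiv), THF, −78 °C; then 5, −78 °C
Reagents that add atoms: potassium bis(trimethylsilyl)amide C[Si](C)(C)[N-][Si](C)(C)C.[K+] (its potassium stays only in 7)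
Why: Still–Gennari modification of the Horner–Wadsworth–Emmons olefination, in which the electron-poor bis(trifluoroethyl) phosphonate and the crown-ether-separated potassium ion make elimination faster than equilibration and so give the (Z)-2-methyl enoate (usually above 15:1), the geometry that becomes the 1(10)-Z olefin of the target.

Step 4
Reactants: 8 ethyl (2Z)-2-methyl-5-[(2R,3R)-2-methyl-3-{[(triethylsilyl)oxy]methyl}oxiran-2-yl]pent-2-enoate
Product: 9 (2Z)-2-methyl-5-[(2R,3R)-2-methyl-3-{[(triethylsilyl)oxy]methyl}oxiran-2-yl]pent-2-en-1-ol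
Conditions: iBu2AlH (2.5 equiv), CH2Cl2, −78 °C; aqueous work-up
Reagents that add atoms: none
Why: 1,2-Reduction of the conjugated ester with iBu2AlH at −78 °C gives the allylic alcohol with the Z geometry intact, and the oxirane and silyl ether do not react at this temperature.

Step 5
Reactants: 9 (2Z)-2-methyl-5-[(2R,3R)-2-methyl-3-{[(triethylsilyl)oxy]methyl}oxiran-2-yl]pent-2-en-1-ol
Product: 10 (2Z)-2-methyl-5-[(2R,3R)-2-methyl-3-{[(triethylsilyl)oxy]methyl}oxiran-2-yl]pent-2-enal
Conditions: MnO2 (activated, 15 equiv), CH2Cl2, rt, dark; used at once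
Reagents that add atoms: none
Why: Heterogeneous MnO2 oxidation acts on the allylic alcohol only and is neutral, so the isomerisation-prone (Z)-2-methyl enal is obtained without Z to E leakage and is used at once.

Step 6
Reactants: 11 acrolein; 12 3-methylbut-2-enoyl chloride
Product: 14 3-chloroprop-1-en-1-yl 3-methylbut-2-enoate (E/Z mixture), via 1-chloroallyl ester 13 (not isolated)
Conditions: ZnCl2 (2 mol%), CH2Cl2, −20 → 0 °C
Reagents that add atoms: none
Why: Lewis-acid-catalysed addition of the acyl chloride across the aldehyde carbonyl gives the 1-chloroallyl ester, whose chloride shifts to the allylic terminus (1,3-allylic transposition) to give the conjugated enol ester, and the E/Z ratio is irrelevant because both isomers give the same allylchromium species.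

Step 7
Reactants: 10 (2Z)-2-methyl-5-[(2R,3R)-2-methyl-3-{[(triethylsilyl)oxy]methyl}oxiran-2-yl]pent-2-enal; 14 3-chloroprop-1-en-1-yl 3-methylbut-2-enoate
Product: 16 (3R,4R,5Z)-4-hydroxy-8-[(2R,3R)-3-(hydroxymethyl)-2-methyloxiran-2-yl]-5-methylocta-1,5-dien-3-yl 3-methylbut-2-enoate, via bis-silyl ether 15 (not isolated)
Conditions: CrCl3 (10 mol%), Mn powder (3 equiv), (S,S)-N,N'-bis(3,5-di-tert-butylsalicylidene)cyclohexane-1,2-diamine (10 mol%), Et3N (20 mol%), Me3SiCl (1.5 equiv), MeCN, rt; then Bu4NF/AcOH (1:1), THF, 0 °C → rt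
Reagents that add atoms: chlorotrimethylsilane C[Si](C)(C)Cl (its silyl group stays only in 15)
Why: Catalytic enantioselective Nozaki–Hiyama–Kishi γ-acyloxyallylation, in which the allylchromium species bearing the chiral ligand (formed from 14 by reduction, Mn being the terminal reductant and Me3SiCl freeing the catalyst from the product alkoxide) adds through its oxygen-bearing carbon to the Si face of the aldehyde in the syn-selective manner typical of this ligand system, which sets 8R and 9R and places the senecioate on O8 and the free hydroxyl on O9 directly, before buffered fluoride removes both silyl groups.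

Step 8
Reactants: 16 (3R,4R,5Z)-4-hydroxy-8-[(2R,3R)-3-(hydroxymethyl)-2-methyloxiran-2-yl]-5-methylocta-1,5-dien-3-yl 3-methylbut-2-enoate; 17 methyl 2-(chloromethyl)prop-2-enoate
Product: 18 methyl (2Z,4R,5R,6Z)-2-(chloromethyl)-5-hydroxy-9-[(2R,3R)-3-(hydroxymethyl)-2-methyloxiran-2-yl]-6-methyl-4-[(3-methylbut-2-enoyl)oxy]nona-2,6-dienoate
Conditions: second-generation Hoveyda–Grubbs catalyst (10 mol%), 17 (10 equiv), CH2Cl2, 40 °C
Reagents that add atoms: none
Why: Olefin cross-metathesis between the monosubstituted alkene and an excess of the 1,1-disubstituted acrylate releases ethene and gives the trisubstituted enoate (ester trans to C8, the thermodynamic geometry, though either isomer would serve in step 10), while the trisubstituted olefins of the chain and of the senecioate are too hindered to enter the ruthenium cycle.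

Step 9
Reactants: 18 methyl (2Z,4R,5R,6Z)-2-(chloromethyl)-5-hydroxy-9-[(2R,3R)-3-(hydroxymethyl)-2-methyloxiran-2-yl]-6-methyl-4-[(3-methylbut-2-enoyl)oxy]nona-2,6-dienoate
Product: 19 methyl (2Z,4R,5R,6Z)-2-(chloromethyl)-9-[(2R,3S)-3-formyl-2-methyloxiran-2-yl]-5-hydroxy-6-methyl-4-[(3-methylbut-2-enoyl)oxy]nona-2,6-dienoate
Conditions: TEMPO (10 mol%), PhI(OAc)2 (1.1 equiv), CH2Cl2, 0 °C → rt
Reagents that add atoms: none
Why: Oxoammonium (TEMPO) oxidation with PhI(OAc)2 as terminal oxidant is selective for the primary alcohol over the hindered secondary allylic one and is mild enough for the oxirane and the allylic chloride, giving the α,β-epoxy aldehyde without epimerisation.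

Step 10
Reactants: 19 methyl (2Z,4R,5R,6Z)-2-(chloromethyl)-9-[(2R,3S)-3-formyl-2-methyloxiran-2-yl]-5-hydroxy-6-methyl-4-[(3-methylbut-2-enoyl)oxy]nona-2,6-dienoate
Product: 22 target CNP0188779.3 (4R,5R,6S,7R,8R,9R,1(10)Z)-4,5-epoxy-9-hydroxy-8-(3-methylbut-2-enoyloxy)germacra-1(10),11(13)-dien-12,6-olide, via allylchromium dichloride 20 (not isolated), via ring-closed chromium alkoxide 21 (not isolated)
Conditions: CrCl2 (6 equiv), NaI (20 mol%), DMF/THF 1:1, rt; 19 added over 8 h (final 2 mM)
Reagents that add atoms: chromium dichloride Cl[Cr]Cl (its atoms stay only in 20 and 21)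
Why: Intramolecular Nozaki–Hiyama (chromium Barbier) allylation under high dilution, in which CrCl2 turns the allylic chloride into the allylchromium species that adds through C7 to the epoxy aldehyde in a cyclic six-membered transition state embedded in the forming ten-membered ring, so that the trans-oxirane, the Z olefin and the C8 ester (macrocyclic stereocontrol, the sense known for 1(10)-Z 4,5-epoxy seco-aldehydes of this family) set 6S and 7R (H-6β, H-7α) and the chromium alkoxide then closes the trans-fused α-methylene-γ-lactone with loss of methoxide, which forms the carbocycle at the bond that nature makes from farnesyl C1 to C10 and the lactone in one operation on the unprotected, fully acylated chain.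

## Compound list

1 | geraniol | CC(C)=CCC/C(C)=C/CO | starting material
2 | (2R,3R)-2,3-epoxygeraniol | OC[C@H]1O[C@]1(C)CCC=C(C)C | intermediate (not isolated)
3 | triethyl{[(2R,3R)-3-methyl-3-(4-methylpent-3-en-1-yl)oxiran-2-yl]methoxy}silane | CC[Si](CC)(CC)OC[C@H]1O[C@]1(C)CCC=C(C)C | intermediate
4 | secondary ozonide (1,2,4-trioxolane) of 3 at the terminal olefin, mixture at the trioxolane CH | CC[Si](CC)(CC)OC[C@H]1O[C@]1(C)CCC2OOC(C)(C)O2 | intermediate (not isolated)
5 | 3-[(2R,3R)-2-methyl-3-{[(triethylsilyl)oxy]methyl}oxiran-2-yl]propanal | CC[Si](CC)(CC)OC[C@H]1O[C@]1(C)CCC=O | intermediate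
6 | ethyl 2-[bis(2,2,2-trifluoroethoxy)phosphoryl]propanoate | CCOC(=O)C(C)P(=O)(OCC(F)(F)F)OCC(F)(F)F | starting material
7 | potassium salt of the carbanion of 6 | CCOC(=O)[C-](C)P(=O)(OCC(F)(F)F)OCC(F)(F)F.[K+] | intermediate (not isolated)
8 | ethyl (2Z)-2-methyl-5-[(2R,3R)-2-methyl-3-{[(triethylsilyl)oxy]methyl}oxiran-2-yl]pent-2-enoate | CC[Si](CC)(CC)OC[C@H]1O[C@]1(C)CC/C=C(C)\C(=O)OCC | intermediate
9 | (2Z)-2-methyl-5-[(2R,3R)-2-methyl-3-{[(triethylsilyl)oxy]methyl}oxiran-2-yl]pent-2-en-1-ol | CC[Si](CC)(CC)OC[C@H]1O[C@]1(C)CC/C=C(C)\CO | intermediate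
10 | (2Z)-2-methyl-5-[(2R,3R)-2-methyl-3-{[(triethylsilyl)oxy]methyl}oxiran-2-yl]pent-2-enal | CC[Si](CC)(CC)OC[C@H]1O[C@]1(C)CC/C=C(C)\C=O | intermediate
11 | acrolein | C=CC=O | starting material
12 | 3-methylbut-2-enoyl chloride (senecioyl chloride) | CC(C)=CC(=O)Cl | starting material
13 | 1-chloroprop-2-en-1-yl 3-methylbut-2-enoate (racemic) | C=CC(Cl)OC(=O)C=C(C)C | intermediate (not isolated)
14 | 3-chloroprop-1-en-1-yl 3-methylbut-2-enoate (E/Z mixture) | ClCC=COC(=O)C=C(C)C | intermediate
15 | 6-O-triethylsilyl 9-O-trimethylsilyl ether of 16 (8R,9R) | CC[Si](CC)(CC)OC[C@H]1O[C@]1(C)CC/C=C(C)\[C@@H](O[Si](C)(C)C)[C@H](OC(=O)C=C(C)C)C=C | intermediate (not isolated)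
16 | (3R,4R,5Z)-4-hydroxy-8-[(2R,3R)-3-(hydroxymethyl)-2-methyloxiran-2-yl]-5-methylocta-1,5-dien-3-yl 3-methylbut-2-enoate | OC[C@H]1O[C@]1(C)CC/C=C(C)\[C@@H](O)[C@H](OC(=O)C=C(C)C)C=C | intermediate
17 | methyl 2-(chloromethyl)prop-2-enoate | C=C(CCl)C(=O)OC | starting material
18 | methyl (2Z,4R,5R,6Z)-2-(chloromethyl)-5-hydroxy-9-[(2R,3R)-3-(hydroxymethyl)-2-methyloxiran-2-yl]-6-methyl-4-[(3-methylbut-2-enoyl)oxy]nona-2,6-dienoate | OC[C@H]1O[C@]1(C)CC/C=C(C)\[C@@H](O)[C@H](OC(=O)C=C(C)C)/C=C(\CCl)C(=O)OC | intermediate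
19 | methyl (2Z,4R,5R,6Z)-2-(chloromethyl)-9-[(2R,3S)-3-formyl-2-methyloxiran-2-yl]-5-hydroxy-6-methyl-4-[(3-methylbut-2-enoyl)oxy]nona-2,6-dienoate | O=C[C@H]1O[C@]1(C)CC/C=C(C)\[C@@H](O)[C@H](OC(=O)C=C(C)C)/C=C(\CCl)C(=O)OC | intermediate
20 | allylchromium dichloride from 19 (CH2–CrCl2 in place of CH2Cl; trivalent chromium; C7=C11 geometry mobile) | O=C[C@H]1O[C@]1(C)CC/C=C(C)\[C@@H](O)[C@H](OC(=O)C=C(C)C)C=C(C[Cr](Cl)Cl)C(=O)OC | intermediate (not isolated)
21 | ring-closed chromium alkoxide: methyl 2-[(ten-membered ring)-7-yl]prop-2-enoate with 6α-O–CrCl2, 7α-H, 8α-senecioate, 9β-OH, 4α,5β-epoxide, 1(10)-Z | Cl[Cr](Cl)O[C@@H]1[C@H]2O[C@]2(C)CC/C=C(C)\[C@@H](O)[C@H](OC(=O)C=C(C)C)[C@H]1C(=C)C(=O)OC | intermediate (not isolated)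
22 | CNP0188779.3: (4R,5R,6S,7R,8R,9R,1(10)Z)-4,5-epoxy-9-hydroxy-8-(3-methylbut-2-enoyloxy)germacra-1(10),11(13)-dien-12,6-olide | C=C1C(=O)O[C@H]2[C@H]1[C@@H](OC(=O)C=C(C)C)[C@H](O)/C(C)=C\CC[C@@]1(C)O[C@H]21 | target

## Step count and risks

Total step count: 10. Longest linear sequence: 9 steps (steps 1–5 and 7–10); step 6 is a one-step side branch.

The three steps most likely to fail:

Step 7 (acyloxyallylation). Risks: moderate ee and syn/anti ratio with a senecioate donor and a hindered (Z)-enal, Me3SiCl-assisted opening of the trisubstituted oxirane, Z to E leakage of 10, and 1,2-acyl shift during desilylation. Fallback, setting out from 10 and coming back at 16: replace the catalytic reaction by a stoichiometric reagent-controlled alkoxyallylboration and a protecting-group exchange. Allyl 4-methoxybenzyl ether is metallated (sec-BuLi, THF, −78 °C) and trapped with (−)-Ipc2BOMe, then BF3·OEt2, to give the (Z)-γ-(4-methoxybenzyloxy)allyldiisopinocampheylborane F1. This adds to 10 at −78 °C through a chair transition state (Si face, syn) and gives, after NaOH/H2O2, the (8R,9R) 9-hydroxy 8-PMB ether F2. Et3SiOTf/2,6-lutidine gives the bis-triethylsilyl ether F3, DDQ (CH2Cl2/pH 7 buffer) frees the 8-hydroxyl in the alcohol F4, and 3-methylbut-2-enoyl chloride 12 (pyridine, DMAP) gives the senecioate F5. Bu4NF/AcOH then removes both silyl groups and returns to 16.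

Step 8 (cross-metathesis). Risks: a 1,1-disubstituted acrylate is a reluctant partner for an olefin that carries an allylic ester, ring closure of the vinyl group onto the senecioate olefin (butenolide, loss of isobutene) can compete, and the 9-OH can alkylate the new allylic chloride. Fallback, setting out from 16 and coming back at 22: make the metathesis intramolecular on a temporary 9-O-acrylate tether. 16 is oxidised (TEMPO, PhI(OAc)2) to the epoxy aldehyde F6, esterified at O9 with 2-(chloromethyl)acrylic acid (N,N'-diisopropylcarbodiimide, DMAP cat.) to the diene F7, and closed with second-generation Grubbs catalyst to the 3-(chloromethyl)-5,6-dihydropyran-2-one F8. CrCl2 under high dilution then forms the C6–C7 bond on the only face of C7 that the tether can reach, giving the bridged hydroxy δ-lactone F9 (as its chromium alkoxide), which translactonises to the more stable γ-lactone, frees the 9-hydroxyl and arrives at 22.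

Step 10 (macrocyclisation). Risks: vinylogous β-elimination of the senecioate from 20 (loss of the C8 oxygen as a dienoate), addition to the wrong aldehyde face, oligomerisation, and reduction of the epoxy aldehyde by divalent chromium.

Further compounds

F1 | step 7 | (Z)-γ-(4-methoxybenzyloxy)allyldiisopinocampheylborane from (−)-Ipc2BOMe | COc1ccc(CO/C=C\CB([C@@H]2C[C@@H]3C[C@H]([C@H]2C)C3(C)C)[C@@H]2C[C@@H]3C[C@H]([C@H]2C)C3(C)C)cc1
F2 | step 7 | (3R,4R,5Z)-3-[(4-methoxybenzyl)oxy]-5-methyl-8-[(2R,3R)-2-methyl-3-{[(triethylsilyl)oxy]methyl}oxiran-2-yl]octa-1,5-dien-4-ol | CC[Si](CC)(CC)OC[C@H]1O[C@]1(C)CC/C=C(C)\[C@@H](O)[C@H](OCc2ccc(OC)cc2)C=C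
F3 | step 7 | 4-O-triethylsilyl ether of F2 | CC[Si](CC)(CC)OC[C@H]1O[C@]1(C)CC/C=C(C)\[C@@H](O[Si](CC)(CC)CC)[C@H](OCc2ccc(OC)cc2)C=C
F4 | step 7 | (3R,4R,5Z)-5-methyl-8-[(2R,3R)-2-methyl-3-{[(triethylsilyl)oxy]methyl}oxiran-2-yl]-4-[(triethylsilyl)oxy]octa-1,5-dien-3-ol | CC[Si](CC)(CC)OC[C@H]1O[C@]1(C)CC/C=C(C)\[C@@H](O[Si](CC)(CC)CC)[C@H](O)C=C
F5 | step 7 | 3-methylbut-2-enoate of F4 (bis-triethylsilyl ether of 16) | CC[Si](CC)(CC)OC[C@H]1O[C@]1(C)CC/C=C(C)\[C@@H](O[Si](CC)(CC)CC)[C@H](OC(=O)C=C(C)C)C=C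
F6 | step 8 | (3R,4R,5Z)-8-[(2R,3S)-3-formyl-2-methyloxiran-2-yl]-4-hydroxy-5-methylocta-1,5-dien-3-yl 3-methylbut-2-enoate | O=C[C@H]1O[C@]1(C)CC/C=C(C)\[C@@H](O)[C@H](OC(=O)C=C(C)C)C=C
F7 | step 8 | (3R,4R,5Z)-4-{[2-(chloromethyl)prop-2-enoyl]oxy}-8-[(2R,3S)-3-formyl-2-methyloxiran-2-yl]-5-methylocta-1,5-dien-3-yl 3-methylbut-2-enoate | O=C[C@H]1O[C@]1(C)CC/C=C(C)\[C@@H](OC(=O)C(=C)CCl)[C@H](OC(=O)C=C(C)C)C=C
F8 | step 8 | (5R,6R)-3-(chloromethyl)-6-{(2Z)-5-[(2R,3S)-3-formyl-2-methyloxiran-2-yl]pent-2-en-2-yl}-2-oxo-5,6-dihydro-2H-pyran-5-yl 3-methylbut-2-enoate | O=C[C@H]1O[C@]1(C)CC/C=C(C)\[C@H]2OC(=O)C(CCl)=C[C@H]2OC(=O)C=C(C)C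
F9 | step 8 | bridged 9,12-δ-lactone with free 6α-hydroxyl, 8α-senecioate, 4α,5β-epoxide and 1(10)-Z olefin | O[C@@H]1[C@H]2O[C@]2(C)CC/C=C(C)\[C@H]3OC(=O)C(=C)[C@@H]1[C@H]3OC(=O)C=C(C)C
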